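- If the chain carriers held steady from before my first reading, I could reckon the chain as taking one constant share of the standing reagent each minute.

| setting | green | blue | spring | dawn | dusk | autumn |
|---|---|---|---|---|---|---|
| substrate | 0.50 M | 0.50 M | 0.50 M | 0.50 M | 0.50 M | 0.50 M |
| reagent | 0.59 equiv | 2.2 equiv | 0.800 equiv | 1.00 equiv | 1.50 equiv | 2.50 equiv |
| transfer agent | 0.050 M | 0.050 M | 0.0500 M | 0.0500 M | 0.0500 M | 0.0500 M |
| initiator | 5 mol% | 5 mol% | 5 mol% | 5 mol% | 5 mol% | 5 mol% |
| remark | run made earlier | run made earlier |  |  |  |  |
| time |  |  | 8.0 min | 8.0 min | 8.0 min | 8.0 min |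

- green (time / min: target / %, substrate / %): 0.667: 5.7, 94.3; 1.00: 8.6, 90.9; 2.00: 14.6, 84.6; 3.00: 19.5, 76.8; 5.00: 27.5, 66.9; 8.00: 34.7, 57.3
- blue (time / min: target / %, substrate / %): 0.667: 18.9, 78.4; 1.00: 27.7, 68.4; 2.00: 46.7, 42.0; 3.00: 59.3, 21.0; 5.00: 63.8, 0; 8.00: 49.6, 0.3

(each reading ± 0.5 percentage points)

- a species is counted by the substrate in it: one ended chains counts as two
- steps thought possible: initiator -> 2 initiating radical; substrate + initiating radical -> capped initiator + first chain carrier; reagent + first chain carrier -> target + second chain carrier; substrate + second chain carrier -> by-product + first chain carrier; transfer agent + first chain carrier -> side product + idle radical; 2 idle radical -> ended radicals; 2 first chain carrier -> ended chains; reagent + target -> over-reaction product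
- "hardly changes" means that all values lie within two and a half points (for a concentration: within two and a half percent of the largest)

* amount of target at the end, in percent of the substrate charged for spring, dawn, dusk, autumn, in this order
* how the row runs (rises, then falls / falls all the way / rises all the way / falls, then rises / hardly changes)

- Fastest rung: the carriers. Blue had lost 21.6% of its substrate by 0.667 min and 31.6% by 1.00 min. The average pace read alike at both readings, so I took the carriers as steady and reckoned with what that left free.
- Next rung: the reagent. Each turn of the chain takes one reagent and one substrate. Counting the substrate lost as reagent spent, I read from blue at 2.00 min 0.153 min⁻¹ for the chain constant, the share of the standing reagent that the chain takes per minute, a pseudo-first-order constant.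
- Green, with its smaller charge, read 0.151 min⁻¹ at 2.00 min. The reagent's lifetime against the chain was therefore 6.54 min.
- Slowest rung: the target. In the blue tail, with substrate at 0%, target fell from 63.8% to 49.6%. I read a lifetime of 11.9 min for blue's target in that tail, longer than the reagent's against the chain.
- I took the clearing time as the moment when the reagent spent by the chain equals the substrate charged. I reckoned that for dusk at 7.18 min, just inside the 8.0 min.
- For autumn I reckoned 3.34 min. That left 4.66 min for autumn's target to fall as blue's had in its tail. The reckoning gave spring and dawn, at 0.800 equiv and 1.00 equiv, no clearing time, and I expected the row to turn near dusk.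
- The forecast gave 43%, 51%, 67% and 41%: rises, then falls. On autumn it said: “substrate is gone by about 3.3 min, then target decays from 70 to about 41 %”.
- The flasks ended at 43.6%, 51.6%, 68.2% and 41.5%: rises, then falls.

    initiator → 2 initiating radical (k = 0.00100 s⁻¹)
    substrate + initiating radical → capped initiator + first chain carrier (k = 6.67 × 10⁶ L mol⁻¹ s⁻¹)
    reagent + first chain carrier → target + second chain carrier (k = 1.05 × 10⁶ L mol⁻¹ s⁻¹)
    substrate + second chain carrier → by-product + first chain carrier (k = 8.93 × 10⁵ L mol⁻¹ s⁻¹)
    transfer agent + first chain carrier → side product + idle radical (kL = 4.18 × 10⁵ L mol⁻¹ s⁻¹)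
    2 idle radical → ended radicals (k = 1.00 × 10⁹ L mol⁻¹ s⁻¹)
    2 first chain carrier → ended chains (k = 2.00 × 10⁷ L mol⁻¹ s⁻¹)
    reagent + target → over-reaction product (k = 0.00364 L mol⁻¹ s⁻¹)

- In spring at 8.00 min, initiator stood at 61.9% of its charge and transfer agent at 61.9%, the two alike. The chain constant 0.153 min⁻¹, run on spring's charge for 8.0 min, reckoned 43.5% of the substrate left. The spring flask held 43.7%.

The runs stem from a simulated flask from invented constants, and the scatter is random.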